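**Retrosynthetic overview**
1. Feature: the ring O and C1–C5 of the tetrahydropyran, with the C3 hydroxyl trans to the C5 side chain, form a 2,4-dideoxyhexopyranose with C6 as its exocyclic carbon. This is the lactol that 2-deoxyribose-5-phosphate aldolase assembles from two-carbon aldehydes.
2. Late: remove the O-benzyl and O-silyl groups. Cut C6–C7 by chelation-controlled 4-(benzyloxy)benzyl Grignard addition to the C5 carbaldehyde, which sets C6. The aldehyde comes from the chloromethyl group by acetate displacement, methanolysis and oxidation.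
3. Middle: cut C1–aryl by aryllithium addition to the lactone, followed by axial hydride delivery to the cyclic oxocarbenium ion. This sets C1 cis to C5.
4. Early: the pyran is the only ring made and it is closed first. The C4–C5 and C2–C3 aldol bonds and the O–C1 hemiacetal form from chloroacetaldehyde and two acetaldehyde units, setting C5 and C3. Both arenes are purchased.

Key step: step 1

Remark: positions are numbered along the heptanoid chain (C1 guaiacyl-bearing ring carbon, C3 ring carbinol, C5 ring carbon carrying the side chain, C6 side-chain carbinol, C7 benzylic CH2). Chloroacetaldehyde is used as its commercial aqueous solution and is drawn as the free aldehyde.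

Step 1
Reactants: 1 chloroacetaldehyde; 2 acetaldehyde (two equivalents)
Product: 5 (4R,6S)-6-(chloromethyl)tetrahydro-2H-pyran-2,4-diol (anomeric mixture), via (S)-4-chloro-3-hydroxybutanal 3 (not isolated), via (3R,5S)-6-chloro-3,5-dihydroxyhexanal 4 (not isolated)
Conditions: 2-deoxyribose-5-phosphate aldolase (E. coli whole cells or lysate), aq. buffer pH 7.2–7.5, slow co-feed of 1 and 2, 25–30 °C; EtOAc extraction
Reagents that add atoms: none
Why: The active-site lysine of this class I aldolase condenses with 2 to an enamine that attacks the carbonyl of acceptor 1 on one face only (C4–C5 bond, giving 3), and 3 then serves as acceptor for a second enzyme-bound enamine that adds in the same facial sense (C2–C3 bond, giving 4). The C5 hydroxyl of 4 adds to the C1 aldehyde in a 6-exo-trig hemiacetalisation (O–C1 bond), and because lactol 5 no longer shows a free aldehyde, the reversible aldol equilibria are drawn forward and a third addition is stopped. This is the known sequential aldolase reaction of chloroacetaldehyde with two acetaldehyde units that supplies statin side-chain lactols, so it is used here on its own proven substrate. C5 (S) and C3 (R in 5, and S from compound 13 on only through a change of CIP ranking) are both fixed by the enzyme's enamine and acceptor facial preference, which gives the 3,5-syn diol and hence a C3 hydroxyl trans to the C5 substituent on the ring, while the anomeric centre is a mixture that step 2 erases. The selectivity needed is cross-aldolisation over self-aldolisation of 2, and it is secured because 1 is the more electrophilic acceptor and is not taken as donor, while slow co-feeding keeps both aldehydes dilute and spares the enzyme.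

Step 2
Reactants: 5 (4R,6S)-6-(chloromethyl)tetrahydro-2H-pyran-2,4-diol
Product: 6 (4R,6S)-6-(chloromethyl)-4-hydroxytetrahydro-2H-pyran-2-one
Conditions: aq. NaOCl (about 1 equiv, metered), AcOH, 15–20 °C
Reagents that add atoms: none
Why: Lactol oxidation by hypochlorous acid, in which the anomeric hemiacetal C–H is oxidised faster than the C4 carbinol when the oxidant is metered, no stereocentre is touched and no arene is yet present to be chlorinated.

Step 3
Reactants: 6 (4R,6S)-6-(chloromethyl)-4-hydroxytetrahydro-2H-pyran-2-one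
Product: 7 (4R,6S)-4-[(tert-butyldimethylsilyl)oxy]-6-(chloromethyl)tetrahydro-2H-pyran-2-one
Conditions: TBSCl, imidazole, DMF, 0 °C → rt
Reagents that add atoms: tert-butyldimethylsilyl chloride, CC(C)(C)[Si](C)(C)Cl
Why: Imidazole-promoted silylation of the secondary alcohol, whose weak base avoids E1cB loss of the β-oxygen from the lactone and whose silyl ether withstands the later aryllithium, acetate, carbonate and Grignard steps.

Step 4
Reactants: 8 4-bromo-2-methoxyphenol
Product: 9 1-(benzyloxy)-4-bromo-2-methoxybenzene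
Conditions: BnBr, K2CO3, acetone, reflux
Reagents that add atoms: benzyl bromide, BrCc1ccccc1
Why: Williamson etherification, which masks the acidic phenol for the halogen–metal exchange with a group that leaves in the final hydrogenolysis.

Step 5
Reactants: 9 1-(benzyloxy)-4-bromo-2-methoxybenzene; 7 (4R,6S)-4-[(tert-butyldimethylsilyl)oxy]-6-(chloromethyl)tetrahydro-2H-pyran-2-one
Product: 11 (4R,6S)-2-[4-(benzyloxy)-3-methoxyphenyl]-4-[(tert-butyldimethylsilyl)oxy]-6-(chloromethyl)tetrahydro-2H-pyran-2-ol (anomeric mixture, in equilibrium with the open δ-hydroxy ketone), via [4-(benzyloxy)-3-methoxyphenyl]lithium 10 (not isolated)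
Conditions: 9, n-BuLi, THF, −78 °C; then 7, −78 °C; AcOH/THF quench at −78 °C
Reagents that add atoms: n-butyllithium, [Li]CCCC (supplies the lithium of 10; none of its atoms stays in 11)
Why: Bromine–lithium exchange followed by 1,2-addition of the aryllithium to a δ-lactone, as in C-aryl glycoside synthesis, where the tetrahedral lithium alkoxide persists at −78 °C and blocks a second addition, the primary chloride is inert at this temperature, the cold acidic quench forestalls epoxide closure of a chlorohydrin alkoxide, and the new anomeric centre is of no consequence.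

Step 6
Reactants: 11 (4R,6S)-2-[4-(benzyloxy)-3-methoxyphenyl]-4-[(tert-butyldimethylsilyl)oxy]-6-(chloromethyl)tetrahydro-2H-pyran-2-ol
Product: 13 (2R,4S,6S)-2-[4-(benzyloxy)-3-methoxyphenyl]-4-[(tert-butyldimethylsilyl)oxy]-6-(chloromethyl)tetrahydro-2H-pyran, via the aryl-stabilised cyclic oxocarbenium ion (C1=O+) 12 (not isolated)
Conditions: Et3SiH, BF3·OEt2, CH2Cl2, −78 → −40 °C; aq. NaHCO3
Reagents that add atoms: none
Why: Ionic (silane/Lewis acid) reduction of a hemiketal, in which 12 adopts the half-chair with the C5 chloromethyl pseudoequatorial and the C3 silyloxy group pseudoaxial, and stereoelectronically favoured axial hydride delivery places the aryl group equatorial, giving (1R) with C1 and C5 cis, which is also the thermodynamically preferred arrangement.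

Step 7
Reactants: 13 (2R,4S,6S)-2-[4-(benzyloxy)-3-methoxyphenyl]-4-[(tert-butyldimethylsilyl)oxy]-6-(chloromethyl)tetrahydro-2H-pyran
Product: 14 {(2S,4S,6R)-6-[4-(benzyloxy)-3-methoxyphenyl]-4-[(tert-butyldimethylsilyl)oxy]tetrahydro-2H-pyran-2-yl}methyl acetate
Conditions: n-Bu4NOAc, NMP, 100 °C
Reagents that add atoms: tetrabutylammonium acetate, CC(=O)[O-].CCCC[N+](CCCC)(CCCC)CCCC
Why: SN2 displacement of the primary chloride by poorly solvated acetate in a dipolar aprotic solvent, the exchange used on the analogous 6-chloromethyl statin building blocks, which occurs at the achiral C6 and leaves C5 untouched.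

Step 8
Reactants: 14 {(2S,4S,6R)-6-[4-(benzyloxy)-3-methoxyphenyl]-4-[(tert-butyldimethylsilyl)oxy]tetrahydro-2H-pyran-2-yl}methyl acetate
Product: 15 {(2S,4S,6R)-6-[4-(benzyloxy)-3-methoxyphenyl]-4-[(tert-butyldimethylsilyl)oxy]tetrahydro-2H-pyran-2-yl}methanol
Conditions: K2CO3 (cat.), MeOH, 0 °C → rt
Reagents that add atoms: none
Why: Base-catalysed transesterification (methanolysis) of a primary acetate under conditions that leave the secondary TBS ether and the benzyl ether intact.

Step 9
Reactants: 15 {(2S,4S,6R)-6-[4-(benzyloxy)-3-methoxyphenyl]-4-[(tert-butyldimethylsilyl)oxy]tetrahydro-2H-pyran-2-yl}methanol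
Product: 16 (2S,4S,6R)-6-[4-(benzyloxy)-3-methoxyphenyl]-4-[(tert-butyldimethylsilyl)oxy]tetrahydro-2H-pyran-2-carbaldehyde
Conditions: Dess–Martin periodinane, CH2Cl2, 0 °C → rt; used at once
Reagents that add atoms: none
Why: Dess–Martin oxidation stops at the aldehyde under nearly neutral conditions, and C5 has no drive to epimerise because the formyl group is already equatorial.

Step 10
Reactants: 17 4-(benzyloxy)benzyl chloride; 16 (2S,4S,6R)-6-[4-(benzyloxy)-3-methoxyphenyl]-4-[(tert-butyldimethylsilyl)oxy]tetrahydro-2H-pyran-2-carbaldehyde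
Product: 19 (1S)-1-{(2S,4S,6R)-6-[4-(benzyloxy)-3-methoxyphenyl]-4-[(tert-butyldimethylsilyl)oxy]tetrahydro-2H-pyran-2-yl}-2-[4-(benzyloxy)phenyl]ethan-1-ol, via 4-(benzyloxy)benzylmagnesium chloride 18 (not isolated)
Conditions: 17, Mg, Et2O (slow addition, dilute), 0 °C → rt; 16, MgBr2·OEt2, CH2Cl2, −78 °C, then 18; sat. aq. NH4Cl
Reagents that add atoms: magnesium, [Mg] (held in 18 only; none stays in 19)
Why: Grignard addition to an α-alkoxy aldehyde under Cram-chelate control, in which Mg(II) ties the aldehyde oxygen to the ring oxygen in a five-membered chelate and the benzyl nucleophile enters from the face flanked by C5–H rather than by C4H2, giving the 5,6-syn relationship, that is (6S).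

Step 11
Reactants: 19 (1S)-1-{(2S,4S,6R)-6-[4-(benzyloxy)-3-methoxyphenyl]-4-[(tert-butyldimethylsilyl)oxy]tetrahydro-2H-pyran-2-yl}-2-[4-(benzyloxy)phenyl]ethan-1-ol
Product: 20 (2R,4S,6S)-2-[4-(benzyloxy)-3-methoxyphenyl]-6-{(1S)-2-[4-(benzyloxy)phenyl]-1-hydroxyethyl}tetrahydro-2H-pyran-4-ol
Conditions: TBAF, THF, rt
Reagents that add atoms: none
Why: Fluoride-mediated desilylation, run while the phenols are still benzylated so that no acid meets the electron-rich benzylic C1–O bond.

Step 12
Reactants: 20 (2R,4S,6S)-2-[4-(benzyloxy)-3-methoxyphenyl]-6-{(1S)-2-[4-(benzyloxy)phenyl]-1-hydroxyethyl}tetrahydro-2H-pyran-4-ol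
Product: 21 rhoiptelol B, (2R,4S,6S)-2-(4-hydroxy-3-methoxyphenyl)-6-[(1S)-1-hydroxy-2-(4-hydroxyphenyl)ethyl]tetrahydro-2H-pyran-4-ol
Conditions: H2 (1 atm), 10% Pd/C, EtOAc, rt; stopped at full debenzylation
Reagents that add atoms: none
Why: Catalytic hydrogenolysis cleaves aryl benzyl ethers far faster than the secondary, ring-held benzylic C1–O bond under neutral conditions, so both phenols are freed without touching a stereocentre.

**Compound list**
1 | chloroacetaldehyde | ClCC=O | starting material
2 | acetaldehyde | CC=O | starting material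
3 | (S)-4-chloro-3-hydroxybutanal | O=CC[C@H](O)CCl | intermediate
4 | (3R,5S)-6-chloro-3,5-dihydroxyhexanal | O=CC[C@H](O)C[C@H](O)CCl | intermediate
5 | (4R,6S)-6-(chloromethyl)tetrahydro-2H-pyran-2,4-diol (anomeric mixture) | OC1C[C@H](O)C[C@@H](CCl)O1 | intermediate
6 | (4R,6S)-6-(chloromethyl)-4-hydroxytetrahydro-2H-pyran-2-one | O=C1C[C@H](O)C[C@@H](CCl)O1 | intermediate
7 | (4R,6S)-4-[(tert-butyldimethylsilyl)oxy]-6-(chloromethyl)tetrahydro-2H-pyran-2-one | O=C1C[C@H](O[Si](C)(C)C(C)(C)C)C[C@@H](CCl)O1 | intermediate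
8 | 4-bromo-2-methoxyphenol | COc1cc(Br)ccc1O | starting material
9 | 1-(benzyloxy)-4-bromo-2-methoxybenzene | COc1cc(Br)ccc1OCc1ccccc1 | intermediate
10 | [4-(benzyloxy)-3-methoxyphenyl]lithium | COc1cc([Li])ccc1OCc1ccccc1 | intermediate
11 | (4R,6S)-2-[4-(benzyloxy)-3-methoxyphenyl]-4-[(tert-butyldimethylsilyl)oxy]-6-(chloromethyl)tetrahydro-2H-pyran-2-ol (anomeric mixture) | COc1cc(C2(O)C[C@H](O[Si](C)(C)C(C)(C)C)C[C@@H](CCl)O2)ccc1OCc1ccccc1 | intermediate
12 | cyclic oxocarbenium ion from 11 (C1=O+, aryl on C1, C3 OTBS, C5 CH2Cl) | COc1cc(C2=[O+][C@H](CCl)C[C@@H](O[Si](C)(C)C(C)(C)C)C2)ccc1OCc1ccccc1 | intermediate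
13 | (2R,4S,6S)-2-[4-(benzyloxy)-3-methoxyphenyl]-4-[(tert-butyldimethylsilyl)oxy]-6-(chloromethyl)tetrahydro-2H-pyran | COc1cc([C@H]2C[C@H](O[Si](C)(C)C(C)(C)C)C[C@@H](CCl)O2)ccc1OCc1ccccc1 | intermediate
14 | {(2S,4S,6R)-6-[4-(benzyloxy)-3-methoxyphenyl]-4-[(tert-butyldimethylsilyl)oxy]tetrahydro-2H-pyran-2-yl}methyl acetate | COc1cc([C@H]2C[C@H](O[Si](C)(C)C(C)(C)C)C[C@@H](COC(C)=O)O2)ccc1OCc1ccccc1 | intermediate
15 | {(2S,4S,6R)-6-[4-(benzyloxy)-3-methoxyphenyl]-4-[(tert-butyldimethylsilyl)oxy]tetrahydro-2H-pyran-2-yl}methanol | COc1cc([C@H]2C[C@H](O[Si](C)(C)C(C)(C)C)C[C@@H](CO)O2)ccc1OCc1ccccc1 | intermediate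
16 | (2S,4S,6R)-6-[4-(benzyloxy)-3-methoxyphenyl]-4-[(tert-butyldimethylsilyl)oxy]tetrahydro-2H-pyran-2-carbaldehyde | COc1cc([C@H]2C[C@H](O[Si](C)(C)C(C)(C)C)C[C@@H](C=O)O2)ccc1OCc1ccccc1 | intermediate
17 | 4-(benzyloxy)benzyl chloride | ClCc1ccc(OCc2ccccc2)cc1 | starting material
18 | 4-(benzyloxy)benzylmagnesium chloride | Cl[Mg]Cc1ccc(OCc2ccccc2)cc1 | intermediate
19 | (1S)-1-{(2S,4S,6R)-6-[4-(benzyloxy)-3-methoxyphenyl]-4-[(tert-butyldimethylsilyl)oxy]tetrahydro-2H-pyran-2-yl}-2-[4-(benzyloxy)phenyl]ethan-1-ol | COc1cc([C@H]2C[C@H](O[Si](C)(C)C(C)(C)C)C[C@@H]([C@@H](O)Cc3ccc(OCc4ccccc4)cc3)O2)ccc1OCc1ccccc1 | intermediate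
20 | (2R,4S,6S)-2-[4-(benzyloxy)-3-methoxyphenyl]-6-{(1S)-2-[4-(benzyloxy)phenyl]-1-hydroxyethyl}tetrahydro-2H-pyran-4-ol | COc1cc([C@H]2C[C@H](O)C[C@@H]([C@@H](O)Cc3ccc(OCc4ccccc4)cc3)O2)ccc1OCc1ccccc1 | intermediate
21 | rhoiptelol B | COc1cc([C@H]2C[C@H](O)C[C@@H]([C@@H](O)Cc3ccc(O)cc3)O2)ccc1O | target

**Total step count:** 12. **Longest linear sequence:** 11 (steps 1–3 and 5–12; step 4 is a one-step side branch).

**Steps most likely to fail**

1. Step 10.
 - Risk: facial selectivity may be poor if the very reactive benzyl Grignard reagent adds before the Mg chelate is organised, and Wurtz homocoupling may deplete 18.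
 - Fallback (from 16, back to the route at 19): the addition of 18 is run in THF at −78 °C without regard to selectivity and gives 19 together with its C6-epimeric (1R)-alcohol F1. The mixture is oxidised with Dess–Martin periodinane to the benzyl ketone F2. C6 is then set by C–H rather than C–C bond formation: L-Selectride in THF at −78 °C is non-chelating and delivers hydride in the polar Felkin–Anh sense, anti to the C5–O ring bond. For the ketone this gives the 5,6-syn (6S) alcohol 19.

2. Step 6.
 - Risk: the ionisation may go astray in three ways. Proton loss from C2 of the oxocarbenium ion may be followed by allylic loss of the C3 silyloxy group, the Lewis acid may cleave the silyl ether, or the electron-rich benzylic ether product may re-ionise and be over-reduced with ring opening.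
 - Fallback (from 11, back to the route at 13): the open hydroxy-ketone tautomer of 11 is reduced with NaBH4 in MeOH at 0 °C to the C1-epimeric 1,5-diol F3. Catalytic camphorsulfonic acid in CH2Cl2 (0 °C → rt) then ionises only the p-alkoxybenzylic carbinol, and the C5 hydroxyl captures the cation in an SN1 cyclodehydration that forms O–C1 instead of C1–H. No hydride source is present. Reversible ring opening should funnel both epimers into the diequatorial 2,6-cis pyran 13.

3. Step 7.
 - Risk: substitution at the β-branched, β-oxygenated primary chloride may be slow, with competing E2 loss of HCl to the exocyclic enol ether and erosion of the silyl ether at the temperature required.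
 - Fallback (from 13, back to the route at 16, bypassing 14 and 15): the far more nucleophilic thiophenolate (PhSNa, DMF, rt → 60 °C) gives the phenyl sulfide F4. One equivalent of mCPBA in CH2Cl2 at −78 °C gives the sulfoxide F5 as a mixture at sulfur. A Pummerer rearrangement (TFAA, 2,6-lutidine, CH2Cl2, 0 °C) raises C6 to the aldehyde oxidation level as the α-trifluoroacetoxy sulfide F6, which is hydrolysed in the same flask with aq. NaHCO3 to aldehyde 16.

**Further compounds**
F1 | step 10 | (1R)-1-{(2S,4S,6R)-6-[4-(benzyloxy)-3-methoxyphenyl]-4-[(tert-butyldimethylsilyl)oxy]tetrahydro-2H-pyran-2-yl}-2-[4-(benzyloxy)phenyl]ethan-1-ol | COc1cc([C@H]2C[C@H](O[Si](C)(C)C(C)(C)C)C[C@@H]([C@H](O)Cc3ccc(OCc4ccccc4)cc3)O2)ccc1OCc1ccccc1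
F2 | step 10 | 1-{(2S,4S,6R)-6-[4-(benzyloxy)-3-methoxyphenyl]-4-[(tert-butyldimethylsilyl)oxy]tetrahydro-2H-pyran-2-yl}-2-[4-(benzyloxy)phenyl]ethan-1-one | COc1cc([C@H]2C[C@H](O[Si](C)(C)C(C)(C)C)C[C@@H](C(=O)Cc3ccc(OCc4ccccc4)cc3)O2)ccc1OCc1ccccc1
F3 | step 6 | (3S,5S)-1-[4-(benzyloxy)-3-methoxyphenyl]-3-[(tert-butyldimethylsilyl)oxy]-6-chlorohexane-1,5-diol (C1 epimers) | COc1cc(C(O)C[C@H](O[Si](C)(C)C(C)(C)C)C[C@H](O)CCl)ccc1OCc1ccccc1
F4 | step 7 | (2R,4S,6S)-2-[4-(benzyloxy)-3-methoxyphenyl]-4-[(tert-butyldimethylsilyl)oxy]-6-[(phenylsulfanyl)methyl]tetrahydro-2H-pyran | COc1cc([C@H]2C[C@H](O[Si](C)(C)C(C)(C)C)C[C@@H](CSc3ccccc3)O2)ccc1OCc1ccccc1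
F5 | step 7 | (2R,4S,6S)-2-[4-(benzyloxy)-3-methoxyphenyl]-4-[(tert-butyldimethylsilyl)oxy]-6-[(phenylsulfinyl)methyl]tetrahydro-2H-pyran (mixture at sulfur) | COc1cc([C@H]2C[C@H](O[Si](C)(C)C(C)(C)C)C[C@@H](CS(=O)c3ccccc3)O2)ccc1OCc1ccccc1
F6 | step 7 | {(2S,4S,6R)-6-[4-(benzyloxy)-3-methoxyphenyl]-4-[(tert-butyldimethylsilyl)oxy]tetrahydro-2H-pyran-2-yl}(phenylsulfanyl)methyl trifluoroacetate (mixture at the new carbon) | COc1cc([C@H]2C[C@H](O[Si](C)(C)C(C)(C)C)C[C@@H](C(OC(=O)C(F)(F)F)Sc3ccccc3)O2)ccc1OCc1ccccc1
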